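I could not carry a fall in percent per minute from the summer run to the flask, since a percent of 72 mM is a different amount from a percent of 48 mM; so I kept the books in mM.

| flask | solid substrate | remark | time |
|---|---|---|---|
| summer | 72 mM | run made earlier |  |
| flask | 48 mM |  | 15 min |

summer run (percent of the solid substrate charged)

| time / min | solid substrate / % | product / % |
|---|---|---|
| 0.333 | 97 | 0 |
| 0.500 | 96 | 0 |
| 0.833 | 91 | 0 |
| 1.33 | 90 | 0 |
| 2.00 | 85 | 2 |
| 3.00 | 80 | 1 |
| 5.00 | 70 | 9 |

(each reading ± 2 percentage points)

1. why nothing more happens at 15 min, or that something still does (for what has run out or reacted, a solid counts together with what of it has only dissolved) (forward and back rates have come level / it is still moving / all of the solid substrate has reacted)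
2. part of the solid substrate that has turned into other species by 15 min (what has only dissolved does not count)
3. amount of product at 15 min, in percent of the solid substrate charged
4. amount of starting material at 15 min, in percent of the solid substrate charged
5. amount of product if the flask were left three thousand times as long, in percent of the solid substrate charged

- solid substrate is a solid; its amount is given per volume of the solution
- at the start none of the solid substrate is in solution
- what has only dissolved of solid substrate counts as not reacted
- the reaction counts as stopped when no species that holds the solid substrate changes by six tenths of a point or more over the second half of the time
- starting material means what is dissolved; the solid is not counted in it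

Between 2.00 min and 5.00 min the summer run's solid substrate fell from 85 % to 70 %, a reading of 3.60 mM min⁻¹. I called this the crawl, the steady amount of solid substrate entering solution per minute after the first quick minutes, a zero-order feed. A constant rate integrates to a straight line, c(solid substrate) = charge − crawl·t.

So the first entry for the flask closed at 13.3 min, earlier than 15 min, and I booked no solid substrate at the asked time. The second entry was what is neither solid nor product: at 5.00 min the summer run's readings left 15.1 mM so, and I carried that amount over unchanged, having given the flask the same crawl by assumption. That is 31.5 % of the flask's charge, my estimate for starting material together with anything else dissolved and not yet product. The last entry, product, took the rest, 68.5 %, and conversion, which counts product among the other species, I put at that estimate or above. With that hold still to pass on, I expected the flask to be still moving, and the whole charge to end as product.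

The forecast, reading the solid's fall as “dissolution slowing as the solution fills”, gave it is still moving, conversion 55 %, product 55 % where I had 68.5 %, starting material 36 %, and 100 % in the long run.

The flask gave it is still moving, conversion 78.8 %, product 72.4 %, starting material 21.2 %, and 100 % in the long run. Its solid substrate stood at 0 % at 15.0 min, and the part not yet product came to 13.2 mM against my 15.1 mM.

    starting material ⇌ intermediate A (K = 0.870, k = 0.00450 s⁻¹)
    intermediate A ⇌ intermediate B (K = 0.420, k = 0.0590 s⁻¹)
    intermediate A ⇌ intermediate C (K = 34.0, k = 0.0240 s⁻¹)
    intermediate C → product (k = 0.0920 s⁻¹)
    solid substrate ⇌ starting material, rate k5*(cs5 - [starting material]) while solid is left; crystals form when [starting material] > cs5 (solubility = 23.0 mM, k = 0.00490 s⁻¹)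

At 7.50 min the crawl leaves the flask 43.8 % of its solid substrate, and the flask held 38.8 %. On the neighbour charged with 120 mM, read at 15 min, the crawl moves 54.0 mM, less than that charge, so the first entry stays open: solid substrate 55.0 %, product 32.4 %. That neighbour stood at 57.2 % solid substrate and 29.1 % product.

Readings and results were computed with constants of no real substance, noise included.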